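## Analysis of the target

Digriseophene A (16) is made of two identical griseophenone-type benzophenone halves joined by a single CH2 group, so it is constitutionally symmetric, has no stereocentre and no double-bond geometry, and every operation can be run twice on one substrate. In each half the phloroglucinol-derived ring A carries, in order round the ring, OCH3 at C1, H at C2, OH at C3, the ketone at C4, OH at C5 and the CH2 bridge at C6, and the bridge links C6 of one half to C6 of the other. The orcinol-derived ring B carries the ketone at C1', OCH3 at C2', H at C3', OH at C4', H at C5' and CH3 at C6'. The sensitive elements are six free phenols, the electron-rich ring A with its open C2 position, and the doubly benzylic CH2 between two oxygenated rings, which is exposed to oxidants and to acid-induced cleavage. The first difficulty is that the ketone is flanked by four ortho substituents (C3–O, C5–O, C2'–O, C6'–CH3), so the C4(=O)–C1' bond is hard to form. The second and third are that the oxygens must be told apart (C1 and C2' methylated, C3, C5 and C4' free, the C2' oxygen being the chelated and least reactive one) and that the bridge must be placed on one of two equivalent ring A positions without chain growth. The strategy rests on ring B: C1' lies between C2' (oxygen) and C6' (CH3) with the second oxygen at C4', which is the arrangement of C6, C1, C5 and C3 in 3-(benzyloxy)-5-methylcyclohex-2-enone (11), whose C6 is the nucleophilic carbon of the kinetic enolate.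

## Retrosynthetic reasoning

16 from 15. The six O–benzyl bonds are cut last. Every hydroxyl that is free in 16 (C3, C5 and C4' of both halves) is carried as a benzyl ether, so one hydrogenolysis ends the route. Acetal protection of ring A was considered; it would need a separate acidic step and would release 3 next to the nucleophilic C2 position.

15 from 14. The two C2'–O–CH3 bonds are cut. In 14 the C2' hydroxyls are the only free ones, so the methyl groups can only go where the target has them; the forward step only has to break the hydrogen bond to the ketone.

14 from 13. Ring B is taken back one oxidation level, to a cyclohexa-1,3-diene carrying a free enol at C2', a benzyl enol ether at C4' and two extra hydrogens at C5' and C6'. This is where the two ring B oxygens become different from each other. It also makes C1' an enolisable carbon instead of an unreactive aromatic position. The forward step must remove one H2 per ring without touching the bridge.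

13 from 8 and 11 (through 12). Both C4(=O)–C1' bonds are cut. This is the most crowded bond of each half, and cutting it here puts the acyl carbon on ring A, where a commercial benzoate already supplies it. The nucleophilic carbon is fixed by kinetic enolate formation rather than by the directing effects of an aromatic ring. An aromatic ring B would offer two competing positions to an acylating agent; enolate 12 offers one. The forward reaction must join a hindered acyl donor to C6 of 12 at carbon, twice.

8 from 7, 6 and 5. These are functional-group changes on ring A only: acyl imidazolide from acid, acid from methyl ester, benzyl ethers from phenols. Nothing skeletal is at stake, which keeps the risk of the route in the acylation.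

5 from 4 and 2. One aryl–CH2 bond of the bridge is cut. This returns a ring that already carries the one-carbon unit as an aminomethyl arm (4) and a second, unmodified molecule of 2. Cutting the bridge one bond at a time means that exactly one carbon is delivered per pair of rings, which holds back chain growth. The cut is made at the ester stage because the two open ring positions of 2 are equivalent by symmetry, so only one constitution can result, and the dimer then carries both acyl carbons through every later step. The forward reaction must unmask an ortho-quinone methide from 4 and have 2 capture it at carbon.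

4 from 2 and 3. The remaining aryl–CH2 bond and the CH2–N bond are cut, returning 2, the one-carbon electrophile 3 and a secondary amine that is released again in the following step. The forward step has to aminomethylate only one of the two equivalent positions of 2.

2 from 1. The C1–O–CH3 bond is cut. The forward step methylates the one hydroxyl of 1 that is not hydrogen-bonded to the ester.

11 from 9 and 10. The enol ether C–O bond is cut. Compound 9 is symmetric, so etherification gives a single product, and the benzyl group marks the future C4' oxygen as the one to be freed at the end.

## Alternatives that were turned down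

Alternative 1: Each ring A is cut at C5–C6 and C1–C2 into a two-carbon ynol ether unit (C6 and C1, already carrying the bridge and the OCH3) and a four-carbon vinylketene unit (C2 to C5). In the forward sense, heating 3-(benzyloxy)cyclobut-2-enone A2 with 1,5-dimethoxypenta-1,4-diyne A1 would open A2 to a vinylketene. A [2+2] addition to each methoxyalkyne, four-electron ring opening and six-electron closure (Danheiser benzannulation) would then give bis[4-(benzyloxy)-2-hydroxy-6-methoxyphenyl]methane A3.
- For: the bridge is present from the start, so the two steps that the chosen route spends on placing one carbon between two rings are not needed, and the three ring A oxygens emerge fully differentiated with the regiochemistry dictated by the mechanism. On control of the bridge this alternative is stronger than the chosen route.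
- Against: A1 is a skipped diyne with two ynol ethers and a doubly propargylic CH2 that is prone to isomerisation. Both A1 and A2 have to be made. Two benzannulations must succeed on one molecule. A3 still lacks both ketones: C4 would have to be aroylated twice, between two oxygens, in competition with C2, which is also flanked by two oxygens. Ring B would have to be built separately as an aroyl donor.
- Comparison: the crowded ketone bond is postponed, not solved, and the overall sequence is longer. The chosen route starts from a benzoate that already carries the C4 acyl carbon and solves the ketone bond in the key step itself.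

Alternative 2: Each ring A is cut at C4–C5 and unravelled to a 4-methoxy-2-pyranone bearing a 2-aryl-2-oxoethyl side chain at its C6, giving the methylene-bridged bis-pyranone A4. In the forward sense Mg(OMe)2 in methanol would open both lactones to methyl esters. The CH2 between the two ketones of each arm would then attack its ester carbonyl (Claisen-type ring closure) and the rings would enolise to 4',4'-di-O-benzyl digriseophene A A5.
- For: ring A would appear with OCH3 at C1 and free hydroxyls at C3 and C5 without any protecting group. The crowded ketone is never made by attack on a hindered carbonyl, because it is already in the chain. A5 is one hydrogenolysis from the target. On protecting-group economy and on the end game this alternative is stronger.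
- Against: A4 needs ring B as a preformed aromatic acyl donor, itself several steps. It needs regioselective O-methylation of a bis(4-hydroxypyranone), and two side-chain acylations on a substrate whose bridging CH2 is also acidic. The opened triketo ester can close in other ways (aldol closure, return to the pyranone), and methoxide can exchange at the β-methoxy enoate, twice in one molecule.
- Comparison: the chosen route offers both coupling partners in a few steps from commercial six-membered rings, no separate aromatic synthesis of ring B, and a bond-forming site fixed by enolate regiochemistry instead of by the folding of a polycarbonyl chain.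

Alternative 3: Each ring B is cut at C1'–C6' and unravelled to a 1-aryl-octane-1,3,5,7-tetraone chain, giving the bis(tetraketone) A6. In the forward sense aqueous KOH would fold each arm by aldol attack of the CH2 next to the aryl ketone on the terminal methyl ketone, and dehydration would give tetra-MOM 2',2'-di-O-demethyl digriseophene A A7.
- For: the closure is biomimetic and ring B aromatises by loss of water, so no oxidant is needed. On redox economy this alternative is stronger, since the chosen route must dehydrogenate in the presence of a doubly benzylic CH2.
- Against: A6 holds eight ketone carbonyls and would have to be assembled by two acylations of a triketone polyanion with a hindered diester. Such chains cyclise readily through oxygen to 4-pyranones and can fold by other aldol or Claisen modes. A7 has both ring B hydroxyls free, and the target needs the methyl on the chelated, less reactive C2' oxygen, so C4'–OH would have to be protected, C2'–OH methylated, and two kinds of protecting group removed.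
- Comparison: the chosen route delivers ring B with its two oxygens already different (free enol at C2', benzyl enol ether at C4'), so the methyl group is placed directly, and it handles stable, isolable intermediates.

Key step: step 8

Remark on the chemistry: enone 11 is used as the racemate, and the methyl-bearing stereocentres of 11, 12 and 13 are written without descriptors because step 9 removes them. Atom labels C1–C6 and C1'–C6' are those defined in the analysis; in the names of 8 and 13 to 16 the locants 3,3' refer to the ring A carbons that carry the CH2 bridge.

## Route

Step 1
Reactants: 1 methyl 2,4,6-trihydroxybenzoate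
Product: 2 methyl 2,6-dihydroxy-4-methoxybenzoate
Conditions: MeI (1.05 equiv), K2CO3 (1.05 equiv), acetone, rt
Reagents that add atoms: iodomethane, CI
Why: Williamson ether synthesis under substrate control: the hydroxyl para to the ester is the most acidic and the only one not held in a hydrogen bond to the ester, so one equivalent of base and MeI should alkylate it preferentially. The two chelated hydroxyls react much more slowly, and any over-methylated material is separable.

Step 2
Reactants: 2 methyl 2,6-dihydroxy-4-methoxybenzoate; 3 formaldehyde
Product: 4 methyl 2,6-dihydroxy-4-methoxy-3-(morpholin-4-ylmethyl)benzoate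
Conditions: morpholine (0.9 equiv), 37% aq CH2O (0.9 equiv), EtOH, 0 °C to rt
Reagents that add atoms: morpholine, C1COCCN1
Why: Mannich reaction (electrophilic aromatic aminomethylation): the iminium ion formed from 3 and morpholine attacks one of the two equivalent open ring positions of 2, each of which is ortho to one hydroxyl and para to the other. A slight deficiency of the iminium partner is meant to hold the reaction at the mono-aminomethyl stage; unreacted 2 is recovered for step 3 and any bis-adduct is removed through its higher basicity.

Step 3
Reactants: 4 methyl 2,6-dihydroxy-4-methoxy-3-(morpholin-4-ylmethyl)benzoate; 2 methyl 2,6-dihydroxy-4-methoxybenzoate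
Product: 5 dimethyl 3,3'-methylenebis(2,6-dihydroxy-4-methoxybenzoate)
Conditions: 2 (3 equiv), xylene, 140 °C, slow N2 stream
Reagents that add atoms: none
Why: Thermal loss of morpholine from the ortho-hydroxybenzylamine 4 (retro-Mannich) gives an ortho-quinone methide, which is captured at carbon by an open ring position of 2 (conjugate addition, then rearomatisation). The excess of 2 is meant to outcompete 4 and 5 as traps, and sweeping out the amine keeps the elimination from reversing. Both open positions of 2 are equivalent, so only one constitution can form.

Step 4
Reactants: 5 dimethyl 3,3'-methylenebis(2,6-dihydroxy-4-methoxybenzoate)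
Product: 6 dimethyl 3,3'-methylenebis[2,6-bis(benzyloxy)-4-methoxybenzoate]
Conditions: BnBr (4.8 equiv), K2CO3, DMF, 60 °C
Reagents that add atoms: benzyl bromide, BrCc1ccccc1
Why: Fourfold Williamson O-benzylation; K2CO3 in warm DMF breaks the hydrogen bonds to the esters and favours O- over C-alkylation of the ester-deactivated rings. Benzyl is chosen so that every phenol that ends up free is released in one final hydrogenolysis.

Step 5
Reactants: 6 dimethyl 3,3'-methylenebis[2,6-bis(benzyloxy)-4-methoxybenzoate]
Product: 7 3,3'-methylenebis[2,6-bis(benzyloxy)-4-methoxybenzoic acid]
Conditions: KOH, DMSO–H2O, 90 °C; then cold 1 M HCl to pH 3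
Reagents that add atoms: potassium hydroxide, [K+].[OH-]
Why: Saponification (acyl–oxygen cleavage) of two di-ortho-alkoxy benzoates; the crowding is met with hot KOH in aqueous DMSO, and aryl benzyl and methyl ethers are inert to base. Acidification is kept cold and mild because 2,4,6-trioxygenated benzoic acids can lose CO2 in strong acid.

Step 6
Reactants: 7 3,3'-methylenebis[2,6-bis(benzyloxy)-4-methoxybenzoic acid]
Product: 8 3,3'-methylenebis{[2,6-bis(benzyloxy)-4-methoxyphenyl](1H-imidazol-1-yl)methanone} (the bis(acyl imidazolide))
Conditions: CDI (2.5 equiv), THF, rt to 50 °C; cold aqueous wash, dry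
Reagents that add atoms: 1,1'-carbonyldiimidazole, O=C(n1ccnc1)n1ccnc1
Why: Carboxylic acid activation with CDI: the carboxylate attacks CDI, the mixed anhydride loses CO2, and imidazole adds to give the acyl imidazolide, which for 2,6-dialkoxybenzoic acids is hindered enough to survive a quick cold wash. The liberated imidazole is washed out because its N–H would quench the enolate in step 8.

Step 7
Reactants: 9 5-methylcyclohexane-1,3-dione; 10 benzyl alcohol
Product: 11 3-(benzyloxy)-5-methylcyclohex-2-en-1-one (racemic)
Conditions: TsOH·H2O (cat.), toluene, reflux, Dean–Stark
Reagents that add atoms: none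
Why: Acid-catalysed enol etherification of a cyclic 1,3-diketone with azeotropic removal of water (vinylogous Fischer esterification). Compound 9 is symmetric, so a single enol ether can form.

Step 8
Reactants: 8 3,3'-methylenebis{[2,6-bis(benzyloxy)-4-methoxyphenyl](1H-imidazol-1-yl)methanone}; 11 3-(benzyloxy)-5-methylcyclohex-2-en-1-one
Product: 13 3,3'-methylenebis{[2,6-bis(benzyloxy)-4-methoxyphenyl][4-(benzyloxy)-2-hydroxy-6-methylcyclohexa-1,3-dien-1-yl]methanone} (chelated enol form; diastereomer mixture), via lithium 5-(benzyloxy)-3-methylcyclohexa-1,5-dien-1-olate 12 (not isolated)
Conditions: 11 (4.4 equiv), LiN(iPr)2 (4.4 equiv), THF, −78 °C; then 8 (1 equiv) in THF, −78 to 0 °C; aq NH4Cl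
Reagents that add atoms: none
Why: LiN(iPr)2 at −78 °C removes a C6 proton of 11 irreversibly and gives the cross-conjugated dienolate 12 and not the extended enolate, as is general for 3-alkoxycyclohex-2-enones (Stork–Danheiser regiochemistry). C6 of 12 adds to each acyl imidazolide carbonyl of 8 through a lithium-bridged tetrahedral intermediate that collapses with loss of imidazolide; this is a Claisen-type C-acylation of a ketone enolate by an N-acyl azole, a known reaction type. Each new β-diketone is more acidic than 11 and is deprotonated at once by a second equivalent of 12, which is why more than two equivalents of 12 per acyl group are used; the resulting chelated lithium diketonate is inert to further acylation, and the 11 that is returned can be recovered. No ring is closed and no lasting stereocentre is created: the acylated carbon enolises, and the methyl-bearing carbons come from racemic 11, so 13 forms as a diastereomer mixture that converges in step 9. The step needs carbon over oxygen acylation and bonding at C6 and not at the γ carbon. The first is secured by the acyl imidazolide, a lithium-coordinating acyl donor with a non-ionising leaving group that reacts through the chelated transition state at carbon. The second is secured by kinetic enolate formation and by keeping the mixture cold so that proton exchange with free 11 does not equilibrate the enolate. The four ortho benzyloxy groups crowd the carbonyls, so the mixture is allowed to warm to 0 °C, and the mild NH4Cl quench keeps the benzyl enol ethers intact.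

Step 9
Reactants: 13 3,3'-methylenebis{[2,6-bis(benzyloxy)-4-methoxyphenyl][4-(benzyloxy)-2-hydroxy-6-methylcyclohexa-1,3-dien-1-yl]methanone}
Product: 14 3,3'-methylenebis{[2,6-bis(benzyloxy)-4-methoxyphenyl][4-(benzyloxy)-2-hydroxy-6-methylphenyl]methanone}
Conditions: DDQ (2.3 equiv), 1,4-dioxane, rt to 50 °C
Reagents that add atoms: none
Why: Dehydrogenation of a cyclohexa-1,3-diene to an arene with DDQ: hydride abstraction from C6'–H gives a cyclohexadienyl cation stabilised by the C2' and C4' oxygens, and loss of a C5' proton gives the phenol, with aromatisation as the driving force. Both methyl-bearing stereocentres vanish, so the diastereomers of 13 converge to one compound. Aryl benzyl ethers and the shielded bridge CH2 are expected to react with DDQ more slowly than the dihydroarene rings.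

Step 10
Reactants: 14 3,3'-methylenebis{[2,6-bis(benzyloxy)-4-methoxyphenyl][4-(benzyloxy)-2-hydroxy-6-methylphenyl]methanone}
Product: 15 3,3'-methylenebis{[2,6-bis(benzyloxy)-4-methoxyphenyl][4-(benzyloxy)-2-methoxy-6-methylphenyl]methanone}
Conditions: MeI, Cs2CO3, DMF, rt
Reagents that add atoms: iodomethane, CI
Why: Williamson methylation of the only free hydroxyls in the molecule; Cs2CO3 in DMF ionises the ketone-chelated C2' phenols and MeI traps the phenoxides. All other oxygens are already capped, so no selectivity question arises.

Step 11
Reactants: 15 3,3'-methylenebis{[2,6-bis(benzyloxy)-4-methoxyphenyl][4-(benzyloxy)-2-methoxy-6-methylphenyl]methanone}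
Product: 16 digriseophene A, 3,3'-methylenebis[(2,6-dihydroxy-4-methoxyphenyl)(4-hydroxy-2-methoxy-6-methylphenyl)methanone]
Conditions: H2 (1 atm), Pd/C, EtOAc–MeOH, rt
Reagents that add atoms: none
Why: Hydrogenolysis of six aryl benzyl ethers over Pd/C. The tetra-ortho-substituted diaryl ketone is too hindered, and after debenzylation too strongly hydrogen-bonded, to be reduced under one atmosphere of hydrogen; the methyl ethers and the diarylmethane are inert.

## Compound list

1 | methyl 2,4,6-trihydroxybenzoate | COC(=O)c1c(O)cc(O)cc1O | starting material
2 | methyl 2,6-dihydroxy-4-methoxybenzoate | COC(=O)c1c(O)cc(OC)cc1O | intermediate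
3 | formaldehyde | C=O | starting material
4 | methyl 2,6-dihydroxy-4-methoxy-3-(morpholin-4-ylmethyl)benzoate | COC(=O)c1c(O)cc(OC)c(CN2CCOCC2)c1O | intermediate
5 | dimethyl 3,3'-methylenebis(2,6-dihydroxy-4-methoxybenzoate) | COc1cc(O)c(C(=O)OC)c(O)c1Cc1c(OC)cc(O)c(C(=O)OC)c1O | intermediate
6 | dimethyl 3,3'-methylenebis[2,6-bis(benzyloxy)-4-methoxybenzoate] | COc1cc(OCc2ccccc2)c(C(=O)OC)c(OCc2ccccc2)c1Cc1c(OC)cc(OCc2ccccc2)c(C(=O)OC)c1OCc1ccccc1 | intermediate
7 | 3,3'-methylenebis[2,6-bis(benzyloxy)-4-methoxybenzoic acid] | COc1cc(OCc2ccccc2)c(C(=O)O)c(OCc2ccccc2)c1Cc1c(OC)cc(OCc2ccccc2)c(C(=O)O)c1OCc1ccccc1 | intermediate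
8 | 3,3'-methylenebis{[2,6-bis(benzyloxy)-4-methoxyphenyl](1H-imidazol-1-yl)methanone} | COc1cc(OCc2ccccc2)c(C(=O)n2ccnc2)c(OCc2ccccc2)c1Cc1c(OC)cc(OCc2ccccc2)c(C(=O)n2ccnc2)c1OCc1ccccc1 | intermediate
9 | 5-methylcyclohexane-1,3-dione | CC1CC(=O)CC(=O)C1 | starting material
10 | benzyl alcohol | OCc1ccccc1 | starting material
11 | 3-(benzyloxy)-5-methylcyclohex-2-en-1-one (racemic) | CC1CC(=O)C=C(OCc2ccccc2)C1 | intermediate
12 | lithium 5-(benzyloxy)-3-methylcyclohexa-1,5-dien-1-olate (racemic; not isolated) | [Li+].CC1CC(OCc2ccccc2)=CC([O-])=C1 | intermediate
13 | 3,3'-methylenebis{[2,6-bis(benzyloxy)-4-methoxyphenyl][4-(benzyloxy)-2-hydroxy-6-methylcyclohexa-1,3-dien-1-yl]methanone} (enol form; mixture of diastereomers at the two methyl-bearing carbons) | COc1cc(OCc2ccccc2)c(C(=O)C2=C(O)C=C(OCc3ccccc3)CC2C)c(OCc2ccccc2)c1Cc1c(OC)cc(OCc2ccccc2)c(C(=O)C2=C(O)C=C(OCc3ccccc3)CC2C)c1OCc1ccccc1 | intermediate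
14 | 3,3'-methylenebis{[2,6-bis(benzyloxy)-4-methoxyphenyl][4-(benzyloxy)-2-hydroxy-6-methylphenyl]methanone} | COc1cc(OCc2ccccc2)c(C(=O)c2c(C)cc(OCc3ccccc3)cc2O)c(OCc2ccccc2)c1Cc1c(OC)cc(OCc2ccccc2)c(C(=O)c2c(C)cc(OCc3ccccc3)cc2O)c1OCc1ccccc1 | intermediate
15 | 3,3'-methylenebis{[2,6-bis(benzyloxy)-4-methoxyphenyl][4-(benzyloxy)-2-methoxy-6-methylphenyl]methanone} | COc1cc(OCc2ccccc2)c(C(=O)c2c(C)cc(OCc3ccccc3)cc2OC)c(OCc2ccccc2)c1Cc1c(OC)cc(OCc2ccccc2)c(C(=O)c2c(C)cc(OCc3ccccc3)cc2OC)c1OCc1ccccc1 | intermediate
16 | digriseophene A, 3,3'-methylenebis[(2,6-dihydroxy-4-methoxyphenyl)(4-hydroxy-2-methoxy-6-methylphenyl)methanone] | COc1cc(O)c(C(=O)c2c(C)cc(O)cc2OC)c(O)c1Cc1c(OC)cc(O)c(C(=O)c2c(C)cc(O)cc2OC)c1O | target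

## Step count and least certain steps

Total: 11 steps. Longest linear sequence: 10 steps (steps 1 to 6 and 8 to 11); step 7 is a one-step side branch.

Step 8 (key step). The carbonyls of 8 are flanked by two benzyloxy groups and sit on electron-rich rings, and the nucleophilic carbon of 12 is next to the methyl-bearing carbon. Attack at carbon may therefore be slow, which would let O-acylation, enolate equilibration to the extended enolate, or stalling after one acylation take over. The fallback forms the same two bonds at the aldehyde oxidation level. It sets out from diester 6 and comes back at 13. LiAlH4 in THF would reduce both esters of 6 to the bis(benzylic alcohol) F1, and MnO2 in CH2Cl2 would give the dialdehyde F2. Addition of dienolate 12 at −78 °C to the far less hindered and more electrophilic formyl groups would give the bis(β-hydroxy ketone) F3. Oxidation of both carbinols with Dess–Martin periodinane would return 13. This detour also avoids steps 5 and 6.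

Step 9. DDQ may abstract hydride from the bridge CH2 between the two oxygenated rings, may slowly oxidise benzyl ethers, or may leave one of the two rings at the dihydro level. The fallback replaces hydride abstraction by a selenoxide elimination; it sets out from 13 and comes back at 14. PhSeCl and pyridine in CH2Cl2 would selenenylate C1' of each β-diketone, anti to the C6' methyl group and therefore syn to C6'–H, to give the bis(selenide) F4. H2O2 at 0 °C would form the selenoxides, which eliminate across C1'–C6' to cross-conjugated dienones that tautomerise to the phenols of 14.

Step 3. Loss of the amine from 4 may need temperatures at which the free amine begins to attack the methyl esters, and the quinone methide may be captured by 4 or by 5 instead of 2, which would lead to chain growth. The fallback turns the amine into a charged leaving group so that the quinone methide is released by base at room temperature; it sets out from 4 and comes back at 5. MeI in acetone at room temperature would quaternise the nitrogen of 4 to 4-{[2,4-dihydroxy-6-methoxy-3-(methoxycarbonyl)phenyl]methyl}-4-methylmorpholin-4-ium iodide F5. NaHCO3 in DMF at room temperature would then expel N-methylmorpholine from F5, and the ortho-quinone methide so formed would be captured by an excess of 2, present as its phenoxide, to give 5.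

Step 5. Acyl–oxygen cleavage at the doubly ortho-substituted esters may stop at the mono-acid, and the electron-rich diacid may lose CO2 during acidification. The fallback cleaves the other bond of the ester; it sets out from 6 and comes back at 7 without a new intermediate. Lithium propanethiolate (LiSPr) in DMF at room temperature would attack the unhindered ester methyl groups in an SN2 reaction, so crowding at the carbonyl no longer matters, and the carboxylate is protonated with a buffer at pH 4 to 5.

Further compounds

F1 | step 8 | {methylenebis[2,4-bis(benzyloxy)-6-methoxy-3,1-phenylene]}dimethanol (bis(benzylic alcohol) of the core) | COc1cc(OCc2ccccc2)c(CO)c(OCc2ccccc2)c1Cc1c(OC)cc(OCc2ccccc2)c(CO)c1OCc1ccccc1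
F2 | step 8 | 3,3'-methylenebis[2,6-bis(benzyloxy)-4-methoxybenzaldehyde] | COc1cc(OCc2ccccc2)c(C=O)c(OCc2ccccc2)c1Cc1c(OC)cc(OCc2ccccc2)c(C=O)c1OCc1ccccc1
F3 | step 8 | 6,6'-{methylenebis[(2,4-bis(benzyloxy)-6-methoxy-3,1-phenylene)(hydroxy)methylene]}bis[3-(benzyloxy)-5-methylcyclohex-2-en-1-one] (bis(β-hydroxy ketone), mixture of diastereomers) | COc1cc(OCc2ccccc2)c(C(O)C2C(C)CC(OCc3ccccc3)=CC2=O)c(OCc2ccccc2)c1Cc1c(OC)cc(OCc2ccccc2)c(C(O)C2C(C)CC(OCc3ccccc3)=CC2=O)c1OCc1ccccc1
F4 | step 9 | 6,6'-{methylenebis[(2,4-bis(benzyloxy)-6-methoxy-3,1-phenylene)carbonyl]}bis[3-(benzyloxy)-5-methyl-6-(phenylselanyl)cyclohex-2-en-1-one] (bis(selenide), mixture of diastereomers) | COc1cc(OCc2ccccc2)c(C(=O)C2([Se]c3ccccc3)C(C)CC(OCc3ccccc3)=CC2=O)c(OCc2ccccc2)c1Cc1c(OC)cc(OCc2ccccc2)c(C(=O)C2([Se]c3ccccc3)C(C)CC(OCc3ccccc3)=CC2=O)c1OCc1ccccc1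
F5 | step 3 | 4-{[2,4-dihydroxy-6-methoxy-3-(methoxycarbonyl)phenyl]methyl}-4-methylmorpholin-4-ium iodide | COC(=O)c1c(O)cc(OC)c(C[N+]2(C)CCOCC2)c1O.[I-]
F0 | step 5 | none | none
A1 | alternative 1 | 1,5-dimethoxypenta-1,4-diyne | COC#CCC#COC
A2 | alternative 1 | 3-(benzyloxy)cyclobut-2-en-1-one | O=C1CC(OCc2ccccc2)=C1
A3 | alternative 1 | bis[4-(benzyloxy)-2-hydroxy-6-methoxyphenyl]methane | COc1cc(OCc2ccccc2)cc(O)c1Cc1c(OC)cc(OCc2ccccc2)cc1O
A4 | alternative 2 | 3,3'-methylenebis{6-[2-(4-(benzyloxy)-2-methoxy-6-methylphenyl)-2-oxoethyl]-4-methoxy-2H-pyran-2-one} | COc1cc(CC(=O)c2c(C)cc(OCc3ccccc3)cc2OC)oc(=O)c1Cc1c(OC)cc(CC(=O)c2c(C)cc(OCc3ccccc3)cc2OC)oc1=O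
A5 | alternative 2 | 4',4'-di-O-benzyl digriseophene A | COc1cc(O)c(C(=O)c2c(C)cc(OCc3ccccc3)cc2OC)c(O)c1Cc1c(OC)cc(O)c(C(=O)c2c(C)cc(OCc3ccccc3)cc2OC)c1O
A6 | alternative 3 | 1,1'-{methylenebis[6-methoxy-2,4-bis(methoxymethoxy)-3,1-phenylene]}bis(octane-1,3,5,7-tetraone) | COc1cc(OCOC)c(C(=O)CC(=O)CC(=O)CC(C)=O)c(OCOC)c1Cc1c(OC)cc(OCOC)c(C(=O)CC(=O)CC(=O)CC(C)=O)c1OCOC
A7 | alternative 3 | tetra-MOM 2',2'-di-O-demethyl digriseophene A | COc1cc(OCOC)c(C(=O)c2c(C)cc(O)cc2O)c(OCOC)c1Cc1c(OC)cc(OCOC)c(C(=O)c2c(C)cc(O)cc2O)c1OCOC
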